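**Remark (assumption):** 18 has no stereocentre, axis or stereogenic double bond, so "single enantiomer" is read as the one achiral constitution given. The sp3 centres of the non-isolated intermediates 10, 13, 14 and 16 are racemic and are erased in the same flask.

## The problem

Broussoflavonol F (18) is kaempferol with two C-bound 3-methylbut-2-enyl (prenyl) groups, one at C-8 of ring A and one at C-3′ of ring B; with no stereogenic element, the task is one of regiochemistry and functional-group tolerance. Ring A is a phloroglucinol nucleus in which C-6 and C-8 are each flanked by two oxygens and are almost equally nucleophilic, so any intermolecular prenylation or halogenation must tell them apart, and a 5-hydroxy-8-alkylflavone can drift to its 6-isomer by acid-induced opening and reclosure of the pyranone (Wessely–Moser). Each prenyl group lies ortho to a phenol (C-8/O-7 and C-3′/O-4′); this array cyclises to a 2,2-dimethylchroman in acid, and the two trisubstituted alkenes exclude hydrogenolysis, boron halides and electrophilic oxidants (peracids, dioxiranes) once they are in place. The oxygen at C-3 must therefore come from an oxidant that ignores isolated alkenes, and the four hydroxyls (acidity 7 > 4′ > 3 > chelated 5) must be distinguishable wherever they are handled. The feature the plan exploits is the position of the two prenylated carbons relative to two ring oxygens: in ring A, C-8 is para to O-5, O-5 has only one open ortho carbon (C-6; the other is the ring-fusion atom C-4a) and lies peri to the C-4 carbonyl, where a Lewis acid can be chelated; in ring B, C-3′ is ortho to O-4′, whose para carbon C-1′ is blocked by the bond to C-2. A prenyl group on O-5 can thus travel O-5 → C-6 → C-8 by two [3,3] shifts (two allyl inversions, linear chain restored), and a 1,1-dimethylallyl group on O-4′ reaches C-3′ by one [3,3] shift (one inversion, linear chain formed). These same two oxygens are the phenols that must be masked while the pyranone is built, so the latent prenyl groups can serve as their protecting groups.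

## Retrosynthesis

**18 ⇒ 17.** The O–CH2 bonds of two methoxymethyl (MOM) acetals at O-3 and O-7 are cut last. An acetal is preferred to benzyl or methyl ethers because its removal needs neither hydrogen nor a boron halide, and to esters because O-7 must stay masked through hydroxide and alkaline peroxide. 17 differs from 18 only by these two groups. The forward step must be mild enough not to add the freed phenols to the neighbouring alkenes.

**17 ⇒ 12 (key disconnection).** Both aryl–CH2 bonds (C-8–C-1″ and C-3′–C-1‴) are cut in one operation. Each C5 unit is returned to the oxygen from which a sigmatropic path leads to that carbon: the ring-A unit to O-5 as a 3-methylbut-2-enyl ether, the ring-B unit to O-4′ as a 2-methylbut-3-en-2-yl ether. Against the neighbouring cuts (intermolecular prenylation of the arene, or a rearrangement launched from O-7, which has two open ortho carbons), this cut makes the regiochemistry a matter of orbital geometry: from O-5 there is one path and it ends at C-8. Precursor 12 is an isomer of 17 with no aryl–prenyl bond and no free phenol, and every substituent in it can be placed by O-alkylation. The forward reaction must carry the ring-A group through C-6 to C-8 without stopping, rearrange the tertiary ether of ring B without ionising it, and do both in one flask.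

**12 ⇒ 11 ⇒ 9.** The third acetal (O-3) is cut to give flavonol 11. In 11 the pyranone is opened at O-1–C-2 and the C-3 oxygen removed, which leads to 2′-hydroxychalcone 9 (oxidative cyclisation in the forward sense). The neighbouring option, a flavone hydroxylated later at C-3, costs extra steps; alkaline hydrogen peroxide is nucleophilic and should not touch the three isolated alkenes that 9 already carries. 9 is acyclic apart from its two benzene rings. The forward step must close the six-membered ring (attack at the benzylic carbon) and not the five-membered one, although a 6′-alkoxy group is present.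

**9 ⇒ 4 + 8.** The Cα=Cβ bond is cut by a retro-aldol condensation into methyl ketone 4 and aldehyde 8, the one convergent union of the route. Each half already holds one latent prenyl group on the correct oxygen. This is preferred to an acylation-based assembly because it needs only base at room temperature, which both ethers tolerate.

**4 ⇒ 2 ⇒ 1 + 3.** Two O–C bonds are cut, and the symmetry of 1 does the work. Its 4-OH is the only hydroxyl not hydrogen-bonded to the acetyl group and takes the acetal (2). The two remaining ortho hydroxyls are equivalent, so mono-alkylation with 3 needs no regiocontrol. It leaves the chelated 2-OH that later becomes O-1, while the prenylated oxygen becomes O-5.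

**8 ⇒ 7 ⇒ 5 + 6.** The tertiary allyl aryl ether cannot be made by SN2 substitution. The vinyl group is therefore traced to an alkyne (7), and the O–C bond to copper-assisted substitution of propargylic chloride 6 by phenol 5.

## Roads not taken

Alternative 1: (the route most would draw first) the same pyranone disconnection, but with both prenyl groups already C-bound in the two halves. This means C-prenylation of 1 and of 5 with 3, protection to acetophenone A1 and aldehyde A2, Claisen–Schmidt condensation to chalcone A3, oxidative cyclisation and removal of three acetals. The forward key step is the Algar–Flynn–Oyamada reaction of A3. The chosen plan is better on three counts: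
- The two C-prenylations are intermolecular alkylations of ambident phenoxides, in which O-alkylation and polyalkylation compete.
- After C-prenylation the two ortho hydroxyls of the ketone are no longer equivalent. Only the one beside the prenyl group may stay free (A1), otherwise ring closure gives the 6-prenyl series, and that distinction rests on a small steric bias.
- Three acetals are needed where the chosen plan needs two, because there the prenyl groups themselves mask O-5 and O-4′. The step count is no lower.

Alternative 2: launch both sigmatropic shifts from the more accessible oxygens O-7 and O-4′ of commercial kaempferol A4. Twofold O-(1,1-dimethylallyl)ation gives bis-ether A5, and a double ortho-Claisen rearrangement (O-7 → C-8, O-4′ → C-3′) would give 18 directly. It is the shortest conceivable route. However, O-7 has two open ortho carbons, and with the 5-OH chelated to the carbonyl no bond-fixation argument reliably favours C-8 over C-6. The 6,3′-diprenyl isomer A6 is therefore to be expected alongside 18 and would be hard to separate. In addition, the 3-OH of A4 competes with the 4′-OH in the alkylation. The chosen plan pays more steps for a ring-A shift that has only one destination.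

Alternative 3: cut both aryl–CH2 bonds as aryl–halogen plus prenyl–metal. Diiodide A7 (from A4 by acetal protection and twofold electrophilic iodination) would undergo a twofold Pd-catalysed coupling with a prenylboron or prenyltin reagent. The iodination faces the same C-6/C-8 ambiguity and must also reach C-3′ of a ring deactivated by conjugation with the pyranone. Each coupling passes through an η3-prenyl–palladium species that can deliver the linear or the 1,1-dimethylallyl isomer, so regiochemical choices remain open on both rings, against none in a [3,3] shift. Four acetals must be cleaved at the end instead of two.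

Key step: step 8

## Steps

Step 1
Reactants: 1 1-(2,4,6-trihydroxyphenyl)ethan-1-one (phloroacetophenone)
Product: 2 1-[2,6-dihydroxy-4-(methoxymethoxy)phenyl]ethan-1-one
Conditions: MOMCl (1.05 equiv), iPr2NEt (1.2 equiv), THF, 0 °C → rt
Reagents that add atoms: chloromethyl methyl ether, COCCl
Why: O-alkylation (acetalisation) of the most acidic, non-chelated 4-OH para to the acetyl group; the two ortho hydroxyls are hydrogen-bonded to the carbonyl and react more slowly, so one equivalent of the hard electrophile should give mainly the 4-mono-acetal.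

Step 2
Reactants: 2 1-[2,6-dihydroxy-4-(methoxymethoxy)phenyl]ethan-1-one; 3 1-bromo-3-methylbut-2-ene (prenyl bromide)
Product: 4 1-{2-hydroxy-4-(methoxymethoxy)-6-[(3-methylbut-2-en-1-yl)oxy]phenyl}ethan-1-one
Conditions: K2CO3 (1.5 equiv), 3 (1.05 equiv), acetone, reflux
Reagents that add atoms: none
Why: Williamson mono-etherification of one of two equivalent chelated hydroxyls; after the first alkylation the remaining hydroxyl is held more firmly by the carbonyl, which should stop the reaction at the mono-ether, and a carbonate base in a dipolar aprotic solvent favours O- over C-alkylation.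

Step 3
Reactants: 5 4-hydroxybenzaldehyde; 6 3-chloro-3-methylbut-1-yne
Product: 7 4-[(2-methylbut-3-yn-2-yl)oxy]benzaldehyde
Conditions: K2CO3, KI (cat.), CuI (cat.), acetone, reflux
Reagents that add atoms: none
Why: Copper-assisted propargylic substitution of the tertiary chloride by the phenoxide (ionisation through a copper acetylide), the standard entry to aryl 1,1-dimethylpropargyl ethers, which are not accessible by SN2.

Step 4
Reactants: 7 4-[(2-methylbut-3-yn-2-yl)oxy]benzaldehyde
Product: 8 4-[(2-methylbut-3-en-2-yl)oxy]benzaldehyde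
Conditions: H2 (1 atm), Lindlar catalyst (Pd/CaCO3–Pb), quinoline, EtOAc, rt, stopped after 1 equiv H2
Reagents that add atoms: none
Why: Lindlar semi-hydrogenation of a terminal alkyne to the terminal alkene; the poisoned catalyst leaves the aromatic aldehyde and the aryl ether untouched, and 8 is kept cold because it is the substrate of a low-barrier Claisen rearrangement.

Step 5
Reactants: 4 1-{2-hydroxy-4-(methoxymethoxy)-6-[(3-methylbut-2-en-1-yl)oxy]phenyl}ethan-1-one; 8 4-[(2-methylbut-3-en-2-yl)oxy]benzaldehyde
Product: 9 (E)-1-{2-hydroxy-4-(methoxymethoxy)-6-[(3-methylbut-2-en-1-yl)oxy]phenyl}-3-{4-[(2-methylbut-3-en-2-yl)oxy]phenyl}prop-2-en-1-one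
Conditions: KOH (aq. 50%, excess), EtOH, 0 °C → rt
Reagents that add atoms: none
Why: Claisen–Schmidt condensation with a non-enolisable aldehyde; E1cB dehydration gives the conjugated E-enone, and the two allyl ethers and the acetal are stable to hydroxide at room temperature.

Step 6
Reactants: 9 (E)-1-{2-hydroxy-4-(methoxymethoxy)-6-[(3-methylbut-2-en-1-yl)oxy]phenyl}-3-{4-[(2-methylbut-3-en-2-yl)oxy]phenyl}prop-2-en-1-one
Product: 11 3-hydroxy-7-(methoxymethoxy)-2-{4-[(2-methylbut-3-en-2-yl)oxy]phenyl}-5-[(3-methylbut-2-en-1-yl)oxy]-4H-chromen-4-one, via trans-dihydroflavonol 10 (not isolated)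
Conditions: 30% H2O2 (excess), aq. NaOH, MeOH–THF, 0 °C → rt
Reagents that add atoms: hydrogen peroxide, OO
Why: Algar–Flynn–Oyamada oxidative cyclisation: hydroperoxide attacks the enone, the 2′-phenoxide closes the six-membered ring at the benzylic carbon (favoured by the 4-alkoxyphenyl group) to racemic trans-dihydroflavonol 10, which excess alkaline peroxide dehydrogenates to 11; the nucleophilic oxidant should spare the three isolated alkenes, and the two centres of 10 vanish in 11.

Step 7
Reactants: 11 3-hydroxy-7-(methoxymethoxy)-2-{4-[(2-methylbut-3-en-2-yl)oxy]phenyl}-5-[(3-methylbut-2-en-1-yl)oxy]-4H-chromen-4-one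
Product: 12 3,7-bis(methoxymethoxy)-2-{4-[(2-methylbut-3-en-2-yl)oxy]phenyl}-5-[(3-methylbut-2-en-1-yl)oxy]-4H-chromen-4-one
Conditions: MOMCl, iPr2NEt, DMAP (cat.), CH2Cl2, 0 °C → 40 °C
Reagents that add atoms: chloromethyl methyl ether, COCCl
Why: Acetalisation of the only free hydroxyl; the 3-O-MOM group keeps the 3-hydroxy-4-keto site from sequestering the lanthanide catalyst of step 8 and is removed later together with the 7-O-MOM group.

Step 8
Reactants: 12 3,7-bis(methoxymethoxy)-2-{4-[(2-methylbut-3-en-2-yl)oxy]phenyl}-5-[(3-methylbut-2-en-1-yl)oxy]-4H-chromen-4-one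
Product: 17 5-hydroxy-2-[4-hydroxy-3-(3-methylbut-2-en-1-yl)phenyl]-3,7-bis(methoxymethoxy)-8-(3-methylbut-2-en-1-yl)-4H-chromen-4-one, via ring-A C-6 dienone 13 (not isolated), via ring-A C-8 dienone 14 (not isolated), via 8-prenyl-5-hydroxy ether 15 (not isolated), via ring-B dienone 16 (not isolated)
Conditions: Eu(fod)3 (10 mol %), NaHCO3, PhCl, 85 °C, then 130 °C, Ar, one flask
Reagents that add atoms: none
Why: Eu(fod)3 chelated between the C-4 carbonyl and O-5 of 12 accelerates the aromatic Claisen shift of the 5-O-prenyl group to C-6, the only open ortho carbon, giving dienone 13 with a 1,1-dimethylallyl group on an sp3 carbon wedged between C-5=O and C-7–OMOM. Relief of this congestion drives a Cope shift across C-6/C-7/C-8 to dienone 14, which now carries the linear prenyl group at C-8 and enolises to the chelated 5-phenol 15; this para-Claisen–Cope relay is an established reaction type for 5-O-prenylated flavanones, flavones and 3,7-protected flavonols. On warming to 130 °C the aryl 1,1-dimethylallyl ether of ring B undergoes the ordinary thermal ortho-Claisen rearrangement through a chair transition state to dienone 16, which can only enolise because the para carbon C-1′ is quaternary, and this gives 17. No ring is closed and no stereocentre is retained, since the sp3 centres of 13, 14 and 16 are lost on tautomerisation. The selectivity needed is positional: C-8 over C-6 is secured by launching from O-5, whose para carbon is C-8, with the second [3,3] shift expected to outrun enolisation of the crowded 13 in the non-basic medium. The linear attachment of both chains follows from the parity of allyl inversions, two for the prenyl ether and one for the 1,1-dimethylallyl ether, and C-3′ and C-5′ are equivalent, so ring B offers no choice. The MOM acetals are not allylic and cannot take part, and NaHCO3 keeps adventitious acid from ionising the tertiary ether or cyclising the new o-prenylphenol.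

Step 9
Reactants: 17 5-hydroxy-2-[4-hydroxy-3-(3-methylbut-2-en-1-yl)phenyl]-3,7-bis(methoxymethoxy)-8-(3-methylbut-2-en-1-yl)-4H-chromen-4-one
Product: 18 Broussoflavonol F, 3,5,7-trihydroxy-2-[4-hydroxy-3-(3-methylbut-2-en-1-yl)phenyl]-8-(3-methylbut-2-en-1-yl)-4H-chromen-4-one
Conditions: HCl (ca. 1 M in MeOH), MeOH–THF, rt → 40 °C; aq. NaHCO3 work-up
Reagents that add atoms: none
Why: Acid-catalysed transacetalisation of the two MOM ethers to methanol; dilute methanolic HCl near room temperature is the usual unmasking of MOM-protected prenylphenols and is to be stopped before hydroalkoxylation of the o-prenylphenols or Wessely–Moser equilibration sets in.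

## Compound list

1 | 1-(2,4,6-trihydroxyphenyl)ethan-1-one | CC(=O)c1c(O)cc(O)cc1O | starting material
2 | 1-[2,6-dihydroxy-4-(methoxymethoxy)phenyl]ethan-1-one | CC(=O)c1c(O)cc(OCOC)cc1O | intermediate
3 | 1-bromo-3-methylbut-2-ene | CC(C)=CCBr | starting material
4 | 1-{2-hydroxy-4-(methoxymethoxy)-6-[(3-methylbut-2-en-1-yl)oxy]phenyl}ethan-1-one | CC(=O)c1c(O)cc(OCOC)cc1OCC=C(C)C | intermediate
5 | 4-hydroxybenzaldehyde | O=Cc1ccc(O)cc1 | starting material
6 | 3-chloro-3-methylbut-1-yne | C#CC(C)(C)Cl | starting material
7 | 4-[(2-methylbut-3-yn-2-yl)oxy]benzaldehyde | O=Cc1ccc(OC(C)(C)C#C)cc1 | intermediate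
8 | 4-[(2-methylbut-3-en-2-yl)oxy]benzaldehyde | O=Cc1ccc(OC(C)(C)C=C)cc1 | intermediate
9 | (E)-1-{2-hydroxy-4-(methoxymethoxy)-6-[(3-methylbut-2-en-1-yl)oxy]phenyl}-3-{4-[(2-methylbut-3-en-2-yl)oxy]phenyl}prop-2-en-1-one | O=C(/C=C/c1ccc(OC(C)(C)C=C)cc1)c1c(O)cc(OCOC)cc1OCC=C(C)C | intermediate
10 | trans-3-hydroxy-7-(methoxymethoxy)-2-{4-[(2-methylbut-3-en-2-yl)oxy]phenyl}-5-[(3-methylbut-2-en-1-yl)oxy]chroman-4-one (racemic; 2R,3R enantiomer drawn) | O=C1c2c(OCC=C(C)C)cc(OCOC)cc2O[C@H](c2ccc(OC(C)(C)C=C)cc2)[C@H]1O | intermediate
11 | 3-hydroxy-7-(methoxymethoxy)-2-{4-[(2-methylbut-3-en-2-yl)oxy]phenyl}-5-[(3-methylbut-2-en-1-yl)oxy]-4H-chromen-4-one | O=c1c(O)c(-c2ccc(OC(C)(C)C=C)cc2)oc2cc(OCOC)cc(OCC=C(C)C)c12 | intermediate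
12 | 3,7-bis(methoxymethoxy)-2-{4-[(2-methylbut-3-en-2-yl)oxy]phenyl}-5-[(3-methylbut-2-en-1-yl)oxy]-4H-chromen-4-one | O=c1c(OCOC)c(-c2ccc(OC(C)(C)C=C)cc2)oc2cc(OCOC)cc(OCC=C(C)C)c12 | intermediate
13 | 3,7-bis(methoxymethoxy)-6-(2-methylbut-3-en-2-yl)-2-{4-[(2-methylbut-3-en-2-yl)oxy]phenyl}-4H-chromene-4,5(6H)-dione (racemic) | O=C1C(C(C)(C)C=C)C(OCOC)=CC2=C1C(=O)C(OCOC)=C(c3ccc(OC(C)(C)C=C)cc3)O2 | intermediate
14 | 3,7-bis(methoxymethoxy)-8-(3-methylbut-2-en-1-yl)-2-{4-[(2-methylbut-3-en-2-yl)oxy]phenyl}-4H-chromene-4,5(8H)-dione (racemic) | O=C1C=C(OCOC)C(CC=C(C)C)C2=C1C(=O)C(OCOC)=C(c3ccc(OC(C)(C)C=C)cc3)O2 | intermediate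
15 | 5-hydroxy-3,7-bis(methoxymethoxy)-8-(3-methylbut-2-en-1-yl)-2-{4-[(2-methylbut-3-en-2-yl)oxy]phenyl}-4H-chromen-4-one | O=c1c(OCOC)c(-c2ccc(OC(C)(C)C=C)cc2)oc2c(CC=C(C)C)c(OCOC)cc(O)c12 | intermediate
16 | 5-hydroxy-3,7-bis(methoxymethoxy)-8-(3-methylbut-2-en-1-yl)-2-[3-(3-methylbut-2-en-1-yl)-4-oxocyclohexa-1,5-dien-1-yl]-4H-chromen-4-one (racemic) | O=c1c(OCOC)c(C3=CC(CC=C(C)C)C(=O)C=C3)oc2c(CC=C(C)C)c(OCOC)cc(O)c12 | intermediate
17 | 5-hydroxy-2-[4-hydroxy-3-(3-methylbut-2-en-1-yl)phenyl]-3,7-bis(methoxymethoxy)-8-(3-methylbut-2-en-1-yl)-4H-chromen-4-one | O=c1c(OCOC)c(-c2ccc(O)c(CC=C(C)C)c2)oc2c(CC=C(C)C)c(OCOC)cc(O)c12 | intermediate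
18 | Broussoflavonol F, 3,5,7-trihydroxy-2-[4-hydroxy-3-(3-methylbut-2-en-1-yl)phenyl]-8-(3-methylbut-2-en-1-yl)-4H-chromen-4-one | CC(C)=CCc1cc(-c2oc3c(CC=C(C)C)c(O)cc(O)c3c(=O)c2O)ccc1O | target

## Step count and risk

Total steps: 9. Longest linear sequence: 7 (steps 1, 2, 5, 6, 7, 8, 9, from 1); the aldehyde branch (steps 3 and 4) joins at step 5.

**Step 8 (key step).** The most likely failure is ionisation of the tertiary allyl aryl ether of ring B, by the Lewis acid or by heat, before it can rearrange in concert. The 4′-oxygen sits on an aryl ring conjugated with the pyranone and is a good leaving group, so the C5 unit could be lost or transferred at random. A second risk is arrest of the ring-A relay at C-6 by premature enolisation. The fallback takes ring B out of the one-flask event; it sets out from 8 and returns to the route at 18. Aldehyde 8 is rearranged on its own (N,N-diethylaniline, 140 °C, a known Claisen rearrangement of this ether type) to 4-hydroxy-3-prenylbenzaldehyde F1. This is protected (MOMCl, iPr2NEt) as 4-(methoxymethoxy)-3-prenylbenzaldehyde F2, the aldehyde met as A2 under Alternative 1. Condensation with 4 as in step 5 gives the 6′-O-prenyl-3-C-prenyl chalcone F3, and oxidation as in step 6 gives the 5-O-prenyl-3′-C-prenyl flavonol F4. Protection as in step 7 gives its 3-O-MOM ether F5. Eu(fod)3 in PhCl at 85 °C then has only the ring-A relay to perform and gives the 8-prenyl-5-hydroxy tris-MOM flavonol F6. Methanolic HCl removes the three acetals and gives 18.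

**Step 6.** The oxidative cyclisation may partition toward five-membered closure at the α-carbon (benzofuranone formation), because the 6′-alkoxy group twists the aryl ketone out of plane and disfavours the six-membered transition state. The fallback separates ring closure from oxygenation; it sets out from 9 and returns at 11. Base-catalysed 6-endo oxa-Michael addition (NaOAc, EtOH, 70 °C) gives the racemic 5-O-prenyl flavanone F7. Dehydrogenation (IBX, DMSO, 80 °C) gives the 5-O-prenyl flavone F8. C-3 lithiation, borylation and oxidation (LDA, THF, −78 °C; B(OMe)3; then H2O2, aq. NaHCO3) install the hydroxyl without an electrophilic oxidant and give 11.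

**Step 9.** Acid may add the freed phenols across the adjacent prenyl double bonds (chroman formation) or open and reclose the pyranone, in competition with acetal cleavage. The fallback replaces the acid-labile groups by ones removed without acid; it sets out from 1 and returns at 18. Ketone 1 is allylated at the 4-OH (allyl bromide, K2CO3, acetone) to the 4-O-allyl ketone F9 and mono-prenylated as in step 2 to the 4-O-allyl-6-O-prenyl ketone F10. Condensation with 8 gives the 4′-O-allyl chalcone F11, and oxidative cyclisation as in step 6 gives the 7-O-allyl flavonol F12. Acetylation (Ac2O, pyridine) gives the 3-O-acetyl-7-O-allyl flavonol F13. Rearrangement as in step 8 gives the diprenylated 3-acetate 7-allyl ether F14; the unactivated 7-O-allyl aryl ether needs far higher temperatures to rearrange and should stay in place. Pd(PPh3)4, K2CO3, MeOH then removes the allyl group by π-allyl transfer to methoxide and the acetate by methanolysis, giving 18.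

**Step 2.** The ambident phenoxide of the electron-rich ring may be C-prenylated, and a second O-alkylation may follow. The fallback avoids a free phenoxide; it sets out from 2 and returns at 4 and makes no new compound. Mitsunobu etherification of 2 with 3-methylbut-2-en-1-ol (PPh3, DIAD, THF, 0 °C) lets the neutral phenol attack an alkoxyphosphonium ion at oxygen.

## Further compounds

F1 | step 8 | 4-hydroxy-3-(3-methylbut-2-en-1-yl)benzaldehyde | O=Cc1ccc(O)c(CC=C(C)C)c1
F2 | step 8 | 4-(methoxymethoxy)-3-(3-methylbut-2-en-1-yl)benzaldehyde | O=Cc1ccc(OCOC)c(CC=C(C)C)c1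
F3 | step 8 | (E)-1-{2-hydroxy-4-(methoxymethoxy)-6-[(3-methylbut-2-en-1-yl)oxy]phenyl}-3-[4-(methoxymethoxy)-3-(3-methylbut-2-en-1-yl)phenyl]prop-2-en-1-one | O=C(/C=C/c1ccc(OCOC)c(CC=C(C)C)c1)c1c(O)cc(OCOC)cc1OCC=C(C)C
F4 | step 8 | 3-hydroxy-7-(methoxymethoxy)-2-[4-(methoxymethoxy)-3-(3-methylbut-2-en-1-yl)phenyl]-5-[(3-methylbut-2-en-1-yl)oxy]-4H-chromen-4-one | O=c1c(O)c(-c2ccc(OCOC)c(CC=C(C)C)c2)oc2cc(OCOC)cc(OCC=C(C)C)c12
F5 | step 8 | 3,7-bis(methoxymethoxy)-2-[4-(methoxymethoxy)-3-(3-methylbut-2-en-1-yl)phenyl]-5-[(3-methylbut-2-en-1-yl)oxy]-4H-chromen-4-one | O=c1c(OCOC)c(-c2ccc(OCOC)c(CC=C(C)C)c2)oc2cc(OCOC)cc(OCC=C(C)C)c12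
F6 | step 8 | 5-hydroxy-3,7-bis(methoxymethoxy)-2-[4-(methoxymethoxy)-3-(3-methylbut-2-en-1-yl)phenyl]-8-(3-methylbut-2-en-1-yl)-4H-chromen-4-one | O=c1c(OCOC)c(-c2ccc(OCOC)c(CC=C(C)C)c2)oc2c(CC=C(C)C)c(OCOC)cc(O)c12
F7 | step 6 | 7-(methoxymethoxy)-2-{4-[(2-methylbut-3-en-2-yl)oxy]phenyl}-5-[(3-methylbut-2-en-1-yl)oxy]chroman-4-one (racemic) | O=C1CC(c2ccc(OC(C)(C)C=C)cc2)Oc2cc(OCOC)cc(OCC=C(C)C)c12
F8 | step 6 | 7-(methoxymethoxy)-2-{4-[(2-methylbut-3-en-2-yl)oxy]phenyl}-5-[(3-methylbut-2-en-1-yl)oxy]-4H-chromen-4-one | O=c1cc(-c2ccc(OC(C)(C)C=C)cc2)oc2cc(OCOC)cc(OCC=C(C)C)c12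
F9 | step 9 | 1-[2,6-dihydroxy-4-(prop-2-en-1-yloxy)phenyl]ethan-1-one | CC(=O)c1c(O)cc(OCC=C)cc1O
F10 | step 9 | 1-{2-hydroxy-6-[(3-methylbut-2-en-1-yl)oxy]-4-(prop-2-en-1-yloxy)phenyl}ethan-1-one | CC(=O)c1c(O)cc(OCC=C)cc1OCC=C(C)C
F11 | step 9 | (E)-1-{2-hydroxy-6-[(3-methylbut-2-en-1-yl)oxy]-4-(prop-2-en-1-yloxy)phenyl}-3-{4-[(2-methylbut-3-en-2-yl)oxy]phenyl}prop-2-en-1-one | O=C(/C=C/c1ccc(OC(C)(C)C=C)cc1)c1c(O)cc(OCC=C)cc1OCC=C(C)C
F12 | step 9 | 3-hydroxy-2-{4-[(2-methylbut-3-en-2-yl)oxy]phenyl}-5-[(3-methylbut-2-en-1-yl)oxy]-7-(prop-2-en-1-yloxy)-4H-chromen-4-one | O=c1c(O)c(-c2ccc(OC(C)(C)C=C)cc2)oc2cc(OCC=C)cc(OCC=C(C)C)c12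
F13 | step 9 | 2-{4-[(2-methylbut-3-en-2-yl)oxy]phenyl}-5-[(3-methylbut-2-en-1-yl)oxy]-4-oxo-7-(prop-2-en-1-yloxy)-4H-chromen-3-yl acetate | CC(=O)Oc1c(-c2ccc(OC(C)(C)C=C)cc2)oc2cc(OCC=C)cc(OCC=C(C)C)c2c1=O
F14 | step 9 | 5-hydroxy-2-[4-hydroxy-3-(3-methylbut-2-en-1-yl)phenyl]-8-(3-methylbut-2-en-1-yl)-4-oxo-7-(prop-2-en-1-yloxy)-4H-chromen-3-yl acetate | CC(=O)Oc1c(-c2ccc(O)c(CC=C(C)C)c2)oc2c(CC=C(C)C)c(OCC=C)cc(O)c2c1=O
F0 | step 2 | none | none
A1 | alternative 1 | 1-[2-hydroxy-4,6-bis(methoxymethoxy)-3-(3-methylbut-2-en-1-yl)phenyl]ethan-1-one | CC(=O)c1c(O)c(CC=C(C)C)c(OCOC)cc1OCOC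
A2 | alternative 1 | 4-(methoxymethoxy)-3-(3-methylbut-2-en-1-yl)benzaldehyde | O=Cc1ccc(OCOC)c(CC=C(C)C)c1
A3 | alternative 1 | (E)-1-[2-hydroxy-4,6-bis(methoxymethoxy)-3-(3-methylbut-2-en-1-yl)phenyl]-3-[4-(methoxymethoxy)-3-(3-methylbut-2-en-1-yl)phenyl]prop-2-en-1-one | O=C(/C=C/c1ccc(OCOC)c(CC=C(C)C)c1)c1c(O)c(CC=C(C)C)c(OCOC)cc1OCOC
A4 | alternative 2 | kaempferol, 3,5,7-trihydroxy-2-(4-hydroxyphenyl)-4H-chromen-4-one | O=c1c(O)c(-c2ccc(O)cc2)oc2cc(O)cc(O)c12
A5 | alternative 2 | 3,5-dihydroxy-7-[(2-methylbut-3-en-2-yl)oxy]-2-{4-[(2-methylbut-3-en-2-yl)oxy]phenyl}-4H-chromen-4-one | O=c1c(O)c(-c2ccc(OC(C)(C)C=C)cc2)oc2cc(OC(C)(C)C=C)cc(O)c12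
A6 | alternative 2 | 3,5,7-trihydroxy-2-[4-hydroxy-3-(3-methylbut-2-en-1-yl)phenyl]-6-(3-methylbut-2-en-1-yl)-4H-chromen-4-one | CC(C)=CCc1cc(-c2oc3cc(O)c(CC=C(C)C)c(O)c3c(=O)c2O)ccc1O
A7 | alternative 3 | 8-iodo-2-[3-iodo-4-(methoxymethoxy)phenyl]-3,5,7-tris(methoxymethoxy)-4H-chromen-4-one | O=c1c(OCOC)c(-c2ccc(OCOC)c(I)c2)oc2c(I)c(OCOC)cc(OCOC)c12
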